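The route rests on the orsellinate substitution of ring A of the 6-linked coumarin (C4a, C5, C6, C7, C8, C8a): this ring is grown onto a finished ring B arene, so no aryl–aryl coupling is needed. One Michael–Claisen operation joins the C2 carbon of ethyl acetoacetate (later C4a) to the methyl-bearing alkene carbon (later C5) of a 2-aryl-but-2-enoate, then the acetyl methyl carbon (later C8) to the enoate carbonyl (later C7), giving the carbocycle at the dihydro level with the aryl group already on C6. The precursor is ethyl (E)-2-[2-(benzyloxy)-6-methoxy-4-methylphenyl]but-2-enoate; aromatisation and two pyranone closures complete the racemic target.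

Key step: step 4

Remark on stereochemistry: the target SMILES fixes no configuration at the 6,8' axis, so the racemic biaryl is made; from 12 onwards every compound is a racemate about this hindered axis.
Remark on ring B: the aryl group enters with the future 7'-methoxy group already as its methyl ether and a benzyl group only on the future lactone oxygen O1', so a single phenol is released before the second pyranone closure and one late methylation suffices.
Remark on 10: the enol drawn has its double bond between ring carbons C1 and C2, so it is named as a cyclohex-1-ene-1-carboxylate; it equilibrates with the diketone enol, and both sp3 centres vanish in step 5.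
Abbreviation: Ar = 2-(benzyloxy)-6-methoxy-4-methylphenyl.

Step 1
Reactants: 1 3-methoxy-5-methylphenol; 2 benzyl bromide
Product: 3 1-(benzyloxy)-3-methoxy-5-methylbenzene
Conditions: K2CO3, DMF, 60 °C
Reagents that add atoms: none
Why: Williamson ether synthesis: the potassium phenoxide displaces bromide at the benzylic carbon (SN2), and no other nucleophilic site is present.

Step 2
Reactants: 3 1-(benzyloxy)-3-methoxy-5-methylbenzene; 4 diethyl oxalate
Product: 6 ethyl 2-[2-(benzyloxy)-6-methoxy-4-methylphenyl]-2-oxoacetate, via [2-(benzyloxy)-6-methoxy-4-methylphenyl]lithium 5 (not isolated)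
Conditions: n-BuLi (1.1 equiv), THF, 0 °C, 1 h; cannulated into 4 (3 equiv), THF, −78 °C; 1 M HCl
Reagents that add atoms: none
Why: Directed ortho-metalation removes the ring hydrogen flanked by both ether oxygens (the doubly activated site of a 3,5-dialkoxytoluene), and inverse addition of the hindered aryllithium to excess oxalate should stop at the α-keto ester because the tetrahedral adduct persists at −78 °C.

Step 3
Reactants: 6 ethyl 2-[2-(benzyloxy)-6-methoxy-4-methylphenyl]-2-oxoacetate
Product: 7 ethyl (E)-2-[2-(benzyloxy)-6-methoxy-4-methylphenyl]but-2-enoate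
Conditions: EtPPh3Br, KN(SiMe3)2, THF, 0 °C; then 6, −78 °C → rt
Reagents that add atoms: ethyltriphenylphosphonium bromide, CC[P+](c1ccccc1)(c1ccccc1)c1ccccc1.[Br-]
Why: Wittig olefination of the non-enolisable, ester-activated keto carbonyl by the non-stabilised ethylidene ylide; the E isomer is drawn, and any Z isomer can be carried on because step 4 erases the alkene geometry.

Step 4
Reactants: 7 ethyl (E)-2-[2-(benzyloxy)-6-methoxy-4-methylphenyl]but-2-enoate; 8 ethyl acetoacetate
Product: 10 ethyl 5-Ar-2-hydroxy-6-methyl-4-oxocyclohex-1-ene-1-carboxylate (racemic; Ar trans to methyl), via diethyl 2-acetyl-4-Ar-3-methylpentanedioate 9 (not isolated)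
Conditions: NaOEt (1.2 equiv), EtOH, reflux; then 1 M HCl, 0 °C
Reagents that add atoms: none
Why: The sodium enolate of 8 attacks the β-carbon of 7 through its C2 carbon (Michael addition) and the resulting ester enolate is protonated by ethanol to give 9; ethoxide then deprotonates the acetyl methyl group, and this enolate acylates at the ethyl ester beside the aryl-bearing carbon with loss of ethoxide. The closest known reaction is the Michael–Claisen condensation of ethyl acetoacetate with ethyl crotonate to ethyl dihydroorsellinate. The ring closes as a 6-(enolexo)-exo-trig Claisen (Dieckmann-type) acylation, and deprotonation of the new 1,3-dione to its stabilised sodium enolate pulls the reversible conjugate addition forward. The two sp3 centres (ring C5 and C6) are set under thermodynamic control, C5 being epimerisable next to the ketone, so aryl and methyl should settle trans; both centres are removed in step 5. The step needs C-alkylation at the acetoacetate C2 carbon and acylation by the methyl ketone only: the β-carbon of 7 carries just H and CH3 and is the sole electrophilic alkene carbon, and every other Claisen mode would give a four-membered ring.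

Step 5
Reactants: 10 ethyl 5-Ar-2-hydroxy-6-methyl-4-oxocyclohex-1-ene-1-carboxylate
Product: 12 ethyl 3-Ar-4,6-dihydroxy-2-methylbenzoate, via ethyl 3-bromo-5-Ar-6-methyl-2,4-dioxocyclohexane-1-carboxylate 11 (not isolated)
Conditions: Br2 (1.0 equiv), DMF, 0 °C; then 80 °C
Reagents that add atoms: none
Why: Halogenation–dehydrohalogenation aromatisation, the usual way from 2,4-dioxocyclohexanecarboxylates to 2,4-dihydroxybenzoates: the enol is brominated between the two carbonyl groups far faster than either arene, and on warming HBr-mediated bromine shift, loss of HBr and enolisation give the arene.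

Step 6
Reactants: 12 ethyl 3-Ar-4,6-dihydroxy-2-methylbenzoate
Product: 13 ethyl 3-Ar-6-hydroxy-4-methoxy-2-methylbenzoate
Conditions: MeI (1.05 equiv), K2CO3 (1.1 equiv), acetone, 40 °C
Reagents that add atoms: iodomethane, CI
Why: Williamson methylation that should select the hydroxyl para to the ester (future O7), because the ortho hydroxyl is held in a hydrogen bond to the ester carbonyl and is alkylated much more slowly, the usual behaviour of 2,4-dihydroxybenzoates.

Step 7
Reactants: 13 ethyl 3-Ar-6-hydroxy-4-methoxy-2-methylbenzoate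
Product: 14 ethyl 6-(acetyloxy)-3-Ar-4-methoxy-2-methylbenzoate
Conditions: Ac2O, pyridine, 4-(dimethylamino)pyridine (cat.), CH2Cl2, rt
Reagents that add atoms: acetic anhydride, CC(=O)OC(C)=O
Why: Nucleophile-catalysed O-acetylation of the remaining hydrogen-bonded phenol through the N-acetylpyridinium ion.

Step 8
Reactants: 14 ethyl 6-(acetyloxy)-3-Ar-4-methoxy-2-methylbenzoate
Product: 15 6-Ar-4-hydroxy-7-methoxy-5-methyl-2H-chromen-2-one
Conditions: LiN(SiMe3)2 (3 equiv), THF, −78 °C → rt; 1 M HCl
Reagents that add atoms: none
Why: Intramolecular Claisen condensation of Baker–Venkataraman type: the lithium enolate of the aryl acetate attacks the neighbouring ethyl ester in a 6-exo-trig closure, ethoxide leaves and the acidic 4-hydroxycoumarin is held as its lithium salt, while LiN(SiMe3)2 is too weak a base to deprotonate the benzylic methyl groups.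

Step 9
Reactants: 15 6-Ar-4-hydroxy-7-methoxy-5-methyl-2H-chromen-2-one
Product: 16 6-Ar-4,7-dimethoxy-5-methyl-2H-chromen-2-one
Conditions: Me2SO4, K2CO3, acetone, reflux
Reagents that add atoms: dimethyl sulfate, COS(=O)(=O)OC
Why: O-alkylation of the 4-hydroxycoumarin anion by the hard electrophile dimethyl sulfate gives the 4-methoxy-2-pyranone, the normal outcome under K2CO3 in acetone, and masks O4 and C3 before the second annulation.

Step 10
Reactants: 16 6-Ar-4,7-dimethoxy-5-methyl-2H-chromen-2-one
Product: 17 6-(2-hydroxy-6-methoxy-4-methylphenyl)-4,7-dimethoxy-5-methyl-2H-chromen-2-one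
Conditions: H2 (1 atm), 10% Pd/C, EtOAc–MeOH, rt
Reagents that add atoms: none
Why: Heterogeneous catalytic hydrogenolysis of the benzyl aryl ether; the methyl ethers are inert and the alkoxy-substituted, arene-conjugated C3–C4 double bond of the coumarin should not be reduced under these mild conditions.

Step 11
Reactants: 17 6-(2-hydroxy-6-methoxy-4-methylphenyl)-4,7-dimethoxy-5-methyl-2H-chromen-2-one
Product: 19 4'-hydroxy-4,7,7'-trimethoxy-5,5'-dimethyl-2H,2'H-[6,8'-bichromene]-2,2'-dione, via aryl hydrogen malonate 18 (not isolated)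
Conditions: Meldrum's acid (1.2 equiv), toluene, 100 °C; evaporate; P2O5 in MeSO3H (Eaton's reagent), 70 °C
Reagents that add atoms: Meldrum's acid (2,2-dimethyl-1,3-dioxane-4,6-dione), CC1(C)OC(=O)CC(=O)O1
Why: The phenol opens Meldrum's acid to the aryl hydrogen malonate with loss of acetone, and Eaton's reagent then effects intramolecular Friedel–Crafts acylation at the only free ortho carbon of ring B (para to its methoxy group) followed by enolisation, a standard two-stage phenol-to-4-hydroxycoumarin annulation.

Step 12
Reactants: 19 4'-hydroxy-4,7,7'-trimethoxy-5,5'-dimethyl-2H,2'H-[6,8'-bichromene]-2,2'-dione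
Product: 20 4,4',7,7'-tetramethoxy-5,5'-dimethyl-2H,2'H-[6,8'-bichromene]-2,2'-dione (racemic)
Conditions: Me2SO4, K2CO3, acetone, reflux
Reagents that add atoms: dimethyl sulfate, COS(=O)(=O)OC
Why: The same O-methylation of a 4-hydroxycoumarin anion as in step 9, now on the pyranone fused to ring B, which should give the tetramethoxy target.

Compound list
1 | 3-methoxy-5-methylphenol (orcinol monomethyl ether) | COc1cc(C)cc(O)c1 | starting material
2 | benzyl bromide | BrCc1ccccc1 | starting material
3 | 1-(benzyloxy)-3-methoxy-5-methylbenzene | COc1cc(C)cc(OCc2ccccc2)c1 | intermediate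
4 | diethyl oxalate | CCOC(=O)C(=O)OCC | starting material
5 | [2-(benzyloxy)-6-methoxy-4-methylphenyl]lithium (not isolated) | [Li]c1c(OC)cc(C)cc1OCc1ccccc1 | intermediate
6 | ethyl 2-[2-(benzyloxy)-6-methoxy-4-methylphenyl]-2-oxoacetate | CCOC(=O)C(=O)c1c(OC)cc(C)cc1OCc1ccccc1 | intermediate
7 | ethyl (E)-2-[2-(benzyloxy)-6-methoxy-4-methylphenyl]but-2-enoate | C/C=C(\c1c(OC)cc(C)cc1OCc1ccccc1)C(=O)OCC | intermediate
8 | ethyl acetoacetate | CCOC(=O)CC(C)=O | starting material
9 | diethyl 2-acetyl-4-[2-(benzyloxy)-6-methoxy-4-methylphenyl]-3-methylpentanedioate (diastereomer mixture, not isolated) | CCOC(=O)C(C(C)=O)C(C)C(c1c(OC)cc(C)cc1OCc1ccccc1)C(=O)OCC | intermediate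
10 | ethyl 5-[2-(benzyloxy)-6-methoxy-4-methylphenyl]-2-hydroxy-6-methyl-4-oxocyclohex-1-ene-1-carboxylate (racemic, aryl trans to methyl; one enantiomer drawn) | CCOC(=O)C1=C(O)CC(=O)[C@@H](c2c(OC)cc(C)cc2OCc2ccccc2)[C@@H]1C | intermediate
11 | ethyl 3-bromo-5-[2-(benzyloxy)-6-methoxy-4-methylphenyl]-6-methyl-2,4-dioxocyclohexane-1-carboxylate (racemic, C1 and C3 undefined, not isolated) | CCOC(=O)C1C(=O)C(Br)C(=O)[C@@H](c2c(OC)cc(C)cc2OCc2ccccc2)[C@@H]1C | intermediate
12 | ethyl 3-[2-(benzyloxy)-6-methoxy-4-methylphenyl]-4,6-dihydroxy-2-methylbenzoate (racemic axis) | CCOC(=O)c1c(O)cc(O)c(-c2c(OC)cc(C)cc2OCc2ccccc2)c1C | intermediate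
13 | ethyl 3-[2-(benzyloxy)-6-methoxy-4-methylphenyl]-6-hydroxy-4-methoxy-2-methylbenzoate (racemic axis) | CCOC(=O)c1c(O)cc(OC)c(-c2c(OC)cc(C)cc2OCc2ccccc2)c1C | intermediate
14 | ethyl 6-(acetyloxy)-3-[2-(benzyloxy)-6-methoxy-4-methylphenyl]-4-methoxy-2-methylbenzoate (racemic axis) | CCOC(=O)c1c(OC(C)=O)cc(OC)c(-c2c(OC)cc(C)cc2OCc2ccccc2)c1C | intermediate
15 | 6-[2-(benzyloxy)-6-methoxy-4-methylphenyl]-4-hydroxy-7-methoxy-5-methyl-2H-chromen-2-one (racemic axis) | COc1cc2oc(=O)cc(O)c2c(C)c1-c1c(OC)cc(C)cc1OCc1ccccc1 | intermediate
16 | 6-[2-(benzyloxy)-6-methoxy-4-methylphenyl]-4,7-dimethoxy-5-methyl-2H-chromen-2-one (racemic axis) | COc1cc2oc(=O)cc(OC)c2c(C)c1-c1c(OC)cc(C)cc1OCc1ccccc1 | intermediate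
17 | 6-(2-hydroxy-6-methoxy-4-methylphenyl)-4,7-dimethoxy-5-methyl-2H-chromen-2-one (racemic axis) | COc1cc2oc(=O)cc(OC)c2c(C)c1-c1c(OC)cc(C)cc1O | intermediate
18 | 3-[2-(4,7-dimethoxy-5-methyl-2-oxo-2H-chromen-6-yl)-3-methoxy-5-methylphenoxy]-3-oxopropanoic acid (racemic axis, not isolated) | COc1cc2oc(=O)cc(OC)c2c(C)c1-c1c(OC)cc(C)cc1OC(=O)CC(=O)O | intermediate
19 | 4'-hydroxy-4,7,7'-trimethoxy-5,5'-dimethyl-2H,2'H-[6,8'-bichromene]-2,2'-dione (racemic axis) | COc1cc2oc(=O)cc(OC)c2c(C)c1-c1c(OC)cc(C)c2c(O)cc(=O)oc12 | intermediate
20 | 4,4',7,7'-tetramethoxy-5,5'-dimethyl-2H,2'H-[6,8'-bichromene]-2,2'-dione (racemic axis) | COc1cc2oc(=O)cc(OC)c2c(C)c1-c1c(OC)cc(C)c2c(OC)cc(=O)oc12 | target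

Total step count: 12. Longest linear sequence: 12 steps (1 to 20; the route is fully linear).

Steps most likely to fail

Step 4. The conjugate addition may stall, because the twisted di-ortho-substituted aryl group shields the alkene and the addition is reversible, and ethoxide may cleave the acetyl group of the open-chain adduct (retro-Claisen) before the ring closes. The fallback sets out from 6 and rejoins the route at 10, exchanging donor and acceptor so that the C5–C6 bond of the future ring A is made first. The keto group of 6 is reduced with NaBH4 (EtOH, −20 °C) to ethyl 2-[2-(benzyloxy)-6-methoxy-4-methylphenyl]-2-hydroxyacetate F1, and ionic deoxygenation (Et3SiH, BF3·OEt2, CH2Cl2, 0 °C) gives ethyl 2-[2-(benzyloxy)-6-methoxy-4-methylphenyl]acetate F2. Its lithium enolate (LiN(SiMe3)2, THF, −78 °C) is added to ethyl 2-acetylbut-2-enoate F3, prepared by Knoevenagel condensation of acetaldehyde with 8 (piperidine cat., −10 °C). This doubly activated acceptor should take up the ester enolate readily and give the same adduct 9, now isolated, which NaOEt in EtOH closes to 10 by the same Claisen acylation.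

Step 5. Electrophilic bromination of the electron-rich ring B or of the resorcinol ring just formed may compete during the warm phase, and HBr may loosen the benzyl ether. The fallback sets out from 10 and rejoins at 12, avoiding any free electrophilic halogen. The dianion of 10 (LiN(i-Pr)2, 2.2 equiv, THF, −78 °C) is selenenylated with PhSeBr at the ester-bearing carbon, the last-formed and most reactive carbanion site, to give ethyl 5-Ar-6-methyl-2,4-dioxo-1-(phenylselanyl)cyclohexane-1-carboxylate F4, with selenium expected anti to the neighbouring methyl group and hence syn to the hydrogen on C6. Oxidation with H2O2 (CH2Cl2, pyridine, 0 °C) should trigger selenoxide syn-elimination towards C6, and enolisation of the resulting cyclohexenedione gives 12.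

Step 3. Attack of the ylide on the keto carbonyl, which is flanked by the 2,6-disubstituted aryl group, may be slow, leaving starting material or diverting the ylide to the ester. The fallback sets out from 6 and rejoins at 7 in two operations. EtMgBr (THF, −78 °C) adds to the more electrophilic keto carbonyl to give ethyl 2-[2-(benzyloxy)-6-methoxy-4-methylphenyl]-2-hydroxybutanoate F5, and dehydration with SOCl2 and pyridine (0 °C) can only proceed towards the ethyl group and gives 7.

Further compounds
F1 | step 4 | ethyl 2-[2-(benzyloxy)-6-methoxy-4-methylphenyl]-2-hydroxyacetate (racemic) | CCOC(=O)C(O)c1c(OC)cc(C)cc1OCc1ccccc1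
F2 | step 4 | ethyl 2-[2-(benzyloxy)-6-methoxy-4-methylphenyl]acetate | CCOC(=O)Cc1c(OC)cc(C)cc1OCc1ccccc1
F3 | step 4 | ethyl 2-acetylbut-2-enoate (E/Z mixture) | CC=C(C(C)=O)C(=O)OCC
F4 | step 5 | ethyl 5-[2-(benzyloxy)-6-methoxy-4-methylphenyl]-6-methyl-2,4-dioxo-1-(phenylselanyl)cyclohexane-1-carboxylate (racemic; selenium cis to H on C6, aryl trans to methyl) | CCOC(=O)[C@]1([Se]c2ccccc2)C(=O)CC(=O)[C@@H](c2c(OC)cc(C)cc2OCc2ccccc2)[C@@H]1C
F5 | step 3 | ethyl 2-[2-(benzyloxy)-6-methoxy-4-methylphenyl]-2-hydroxybutanoate (racemic) | CCOC(=O)C(O)(CC)c1c(OC)cc(C)cc1OCc1ccccc1
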